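The data stem from a simulated flask with constants of no real substance; noise was put on by code.

Don't trust an excess taken from one reading: the right-handed product peak in the north run is so small that a scatter of 1 percentage point swings the figure. Pool the readings and work in powers of ten.

- north: left-handed substrate 0.10 M; right-handed substrate 0.10 M; partner 1.2 equiv; protic impurity 0.030 M; free catalyst 3 mol%; run made earlier
- flask: left-handed substrate 0.10 M; partner 1.20 equiv; protic impurity 0.0300 M; free catalyst 2 mol%; right-handed substrate 0.10 M; time 8.0 min

north run (percent of the left-handed substrate and right-handed substrate together charged)

| time / s | left-handed product / % | right-handed product / % | left-handed substrate / % |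
|---|---|---|---|
| 10.0 | 6.6 | 2.4 | 42.0 |
| 15.0 | 9.0 | 0.9 | 40.1 |
| 25.0 | 15.7 | 4.1 | 35.1 |
| 50.0 | 22.9 | 3.1 | 26.1 |
| 90.0 | 29.3 | 4.1 | 20.4 |

(readings scatter by 1 percentage point)

- free catalyst is single-handed; left-handed substrate and right-handed substrate are mirror images of each other, charged as a racemate, each of them at the stated concentration
- an excess is below zero if the other one leads
- no earlier run changes the charge of free catalyst; that part of a forecast is a guess

- excess of left-handed product over right-handed product in the product at 25 s
- excess of left-handed product over right-handed product in the product at 8.0 min
- part of the left-handed substrate and right-handed substrate charged together that has reacted at 8.0 min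

Pool the north readings from 50.0 s on: left-handed over right-handed product is 7.25, so its base-ten logarithm is 0.860. This is the product logarithm, a reading that carries the scatter. Now turn the question round. For the right-handed product to lead, this logarithm must fall below zero, so the north run stands 0.860 of a power of ten from the opposite outcome. Pooled up to 25.0 s, the ratio is 4.23, a logarithm of 0.626, lower than the later one.

Guess that the smaller catalyst charge scales both products alike, and that the ratio read from 50.0 s on still stands at 8.0 min, so the logarithms carry over. With excess = (ratio − 1)/(ratio + 1), this reckoning gives 61.8 % at 25 s and 75.8 % at 8.0 min.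

The forecast differs from this reckoning on both excesses: 77 %, then 72 %, with 33 % reacted. Its ground: “The left-handed substrate reacts much faster than the right-handed one.”

The flask gives 68.0 % at 25 s and 75.6 % at 8.0 min, with 37.3 % reacted; partner, the limiting reagent, stands at 0.067 % of its charge.

    free catalyst + left-handed substrate ⇌ catalyst intermediate A (K = 160 M⁻¹, k = 25.0 M⁻¹ s⁻¹)
    free catalyst + right-handed substrate ⇌ catalyst intermediate B (K = 10.4 M⁻¹, k = 107 M⁻¹ s⁻¹)
    partner + catalyst intermediate A → free catalyst + left-handed product (k = 8.15 M⁻¹ s⁻¹)
    partner + catalyst intermediate B → free catalyst + right-handed product (k = 3.71 M⁻¹ s⁻¹)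
    left-handed substrate ⇌ right-handed substrate (k = 6.19 × 10⁻⁴ s⁻¹)
    2 partner → self-condensation product (k = 0.0615 M⁻¹ s⁻¹)
    partner + protic impurity → quenched reagent (k = 0.0288 M⁻¹ s⁻¹)

At 8.0 min the flask's logarithm is 0.857, beside the carried 0.860. Take away the reverse step of catalyst intermediate B to free catalyst + right-handed substrate, and the excess goes from 75.6 % to −68.2 %, a logarithm of −0.723: the right-handed product leads. That step is the main reason for the left-handed lead in the flask at 8.0 min; backward turnover there is 99.3 % of the forward turnover to catalyst intermediate B.

For the neighbour flask with 0.12 M of protic impurity, guess that the protic impurity scales both products alike; the carried 0.860 then gives an excess of 75.8 %. Computed at 8.0 min, that flask gives 76.2 %.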